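What happens late in a run, once target stands beside reagent?

    substrate + second chain carrier → by-product + first chain carrier (k1 = 21000 /M/s)
    reagent + first chain carrier → target + second chain carrier (k2 = 1.2 × 10⁵ /M/s)
    initiator → 2 initiating radical (k3 = 0.0018 /min)
    2 first chain carrier → ended chains (k4 = 1 × 10⁸ /M/s)
    substrate + initiating radical → capped initiator + first chain carrier (k5 = 2.9 × 10⁵ /M/s)
    reagent + target → over-reaction product (k6 = 0.0077 /M/min)

all flasks: reagent 0.171 M; initiator 1.1 mM
- south-east: substrate 0.057 M (fed, over 6.00 h); time 6.0 h; a stirred flask in which substrate is dosed at a steady rate over 6.00 h without added volume, worked up at 6.0 h
- north-east: substrate 0.057 M; time 6.0 h; everything together in a closed stirred flask, run for 6.0 h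
- south-west: substrate 0.057 M; time 6.0 h; plug flow through a tube for 6.0 h, no back-mixing
- north: substrate 0.057 M; a single well-mixed tank run continuously and read at steady state, 6.0 h in it on average

- in percentages every species weighs as the substrate in it: one ended chains counts as two
- two of one species on the left: rate k times its square, two consumed each time
- the stated concentrations are those of everything mixed, before any reaction; amounts are the same in each set-up
- the feed brings no volume worth counting
- run time (south-east): 6.0 h

* the set-up with the highest share of target in all that became target or over-reaction product, at the outlet or at the end ("none" if the first two lie within 2 percentage points) (south-east / north-east / south-west / north / none)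
* share of target in all that became target or over-reaction product, at the outlet or at the end, south-east
* share of target in all that became target or over-reaction product, at the outlet or at the end, north-east
* share of target in all that became target or over-reaction product, at the outlet or at the end, south-west
* share of target in all that became target or over-reaction product, at the outlet or at the end, north

**Does target appear quickly?** Yes, by my estimate. If chain starts balance chain ends, the reagent step runs at 3.73 × 10⁻⁴ M/s at the start. In the north-east flask that would use up the substrate in 2.55 min, far shorter than the 8.8 h half-life of target against reagent as charged. In the south-east flask the feed of 2.64 × 10⁻⁶ M/s is far below that chain rate, so I let target appear as substrate arrives.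

**What then needs counting?** The loss of target to reagent. Let k be 0.0077 /M/min, B the reagent a target meets, and t the run time. I carry the exposure x = k·B·t, the number of target lifetimes in a run. With B held steady this is a pseudo-first-order loss.

**And for the dosed flask?** Target P obeys dP/dt = r − k·B·P, with r the feed. Integrated, its share is (1 − e^(−x))/x. Target piles up in proportion to time, so its time-weighted reagent is the charge less 0.667 of the substrate charge, 0.133 M. South-east then has x = 0.369 and a share of 83.6%.

**The weak spot?** Closed flasks. In north-east, and in each slice of the south-west tube, target sits for the whole 6.0 h. With the reagent left after the chain, 0.114 M, x is 0.316 and the share e^(−x) is 72.9%. The over-reaction takes reagent too, and I have not counted that here. I stop before the tank.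

The forecast names south-east and gives 84.2% there, 74.6% for north-east, 74.6% for south-west and 78% for north, saying “Batch and plug flow are identical”. My own figures are lower than its figures for south-east and the closed flasks.

The simulation gives 84.3% for south-east, 74.6% for north-east, 74.6% for south-west and 78.0% for north, so the best is south-east.

For south-east, the exposure reckoning stands 0.70 percentage points below the result. The neighbour is the same dosed flask with 0.68 M of reagent. There target meets 0.642 M, so x is 1.78, larger than in south-east, and the share is 46.7%. That neighbour gave 47.7%, ending with 47.7% target and 52.3% over-reaction product, in percent of the substrate charged, and with 87.2% of its reagent remaining.

(The numbers of this flask are made up; what happens was integrated by code.)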